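(All runs stem from a simulated flask on assumed constants.)

Z in the ochre run refuses to fall past a certain point, and the flasks asked about share the charge that makes this point useful.

common to all: Z 0.50 M

|  | J | remark | time |
|---|---|---|---|
| green | 12 mM | run made earlier |  |
| ochre | 50 mM | run made earlier |  |
| epsilon | 25 mM |  | 50 min |
| alpha | 25 mM |  | 200 min |

| run | time / min | X / % | Z / % |
|---|---|---|---|
| green | 6.00 | 27.1 | 72.3 |
| green | 12.0 | 40.2 | 61.2 |
| green | 20.0 | 48.1 | 52.1 |
| green | 25.0 | 49.7 | 49.4 |
| green | 30.0 | 51.6 | 48.2 |
| ochre | 6.00 | 51.5 | 48.6 |
| ochre | 12.0 | 55.7 | 44.7 |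
| ochre | 20.0 | 55.9 | 43.1 |
| ochre | 25.0 | 55.9 | 42.5 |
| ochre | 30.0 | 56.7 | 42.9 |

(standard deviation of a reading: 0.5 percentage points)

- the average divides the monomer in chains by the number of chains begun, living and dead together
- the earlier runs were read with a standard deviation of 0.5 percentage points
- steps that have been proposed: Z + J -> G + X; Z + G -> X + G; X + G -> Z + G; X -> Q; 2 G -> D
- the earlier runs do not show the number of chains; that part of a forecast is a guess

* which of the two ends with the longer chains by the average number of monomer units in a chain (chains begun, living or dead) ("neither" if they lie within 10%) (epsilon / alpha / neither)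
* average number of monomer units in a chain (chains begun, living or dead) at the end, epsilon
* average number of monomer units in a chain (chains begun, living or dead) at the end, alpha

Read down the ochre Z column, the readings from 20.0 min on are 43.1%, 42.5% and 42.9%, a spread close to the scatter of 0.5 percentage points, with X flat beside them. Read across, the green run has 48.2% of its Z left at 30.0 min, where the ochre run had 48.6% left at 6.00 min, so the green run took 5.00 times as long with 4.17 times less J.

The pace therefore follows J, and the working assumption is that the end point does not: Z stops at a standing concentration, [Z]e = 0.214 M, where addition and return balance, the equilibrium monomer concentration. At that pace epsilon arrives near 40.0 min, earlier than its 50 min. Counting what is left, and guessing that each J begins one chain, the length is the charged [Z], less any share passed to Q, less [Z]e, all over the charged [J]; with no Q this gives 11.4 for epsilon and alpha.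

The forecast, which finds that the speed-up “points to reversible propagation”, sets values lower than 11.4 after allowing for Q: 11.1 for epsilon, 10.6 for alpha, and neither as the longer.

    Z + J → G + X (k = 0.480 L mol⁻¹ s⁻¹)
    Z + G → X + G, rate k2*[G]*[Z] (k = 0.160 L mol⁻¹ s⁻¹)
    X + G → Z + G, rate k3*[G] as long as [X] is above zero (k = 0.0340 s⁻¹)
    X → Q (k = 4.60 × 10⁻⁶ s⁻¹)
    2 G → D (k = 0.0260 L mol⁻¹ s⁻¹)

The flasks give 11.3 for epsilon and 10.9 for alpha, a gap less than the margin of 10%, so the answer is neither. Alpha ends with 42.5% of its Z left and 3.00% passed to Q, and with that share the rule gives 10.8. The neighbour flask, alpha with 0.30 M of Z, should by [Z]e keep 71.3% of its Z, and it keeps 70.8%. With its 1.53% passed to Q, the rule gives 3.25, and the neighbour flask ends at 3.32.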